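**Retrosynthetic overview**
- Feature: in ring B (C6–C11) the chlorinated carbon C9 lies 1,4 to the spiro carbon C6, so ring B is a para-substituted phenol in disguise (C9 = phenol carbon, C6 = para carbon). C6 is bonded to C5, the ring-A carbon that carries the exocyclic CH2.
- Key disconnection C5–C6: a palladium-catalysed dearomative alkenylation of phenol 11 (2-bromoallyl terminus) closes ring A and gives the spiro cyclohexadienone 12.
- Phenol 11 comes from anisole and methyl 3-methylbut-2-enoate (aryl–C1 bond), an enamine-catalysed α-bromination (C2) and a Cornforth-controlled 2-bromoallylation (C3).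
- After the key step the C3 hydroxyl captures the enone arm on its own face (C7) as an ether bridge, the other arm is reduced, and the bridge is reopened. Reductive bromination (C8), axial methyl addition and chlorination with retention (C9) finish ring B.
- Ring order: ring B enters as the arene of anisole; ring A is formed in step 9.

Key step: step 9

Remark: target locants are used for all spiro compounds (C1 CMe2, C2 CHBr, C3 CHOH, C4 CH2, C5 C=CH2, C6 spiro, C7 CH2, C8 CHBr, C9 CClMe, C10/C11 CH2); the ether-bridged compounds are assumed to form as the C7 epimer drawn, which is immaterial because C7 returns to CH2.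

Step 1
Reactants: 1 anisole; 2 methyl 3-methylbut-2-enoate
Product: 3 methyl 3-(4-methoxyphenyl)-3-methylbutanoate
Conditions: AlCl3 (1.5 equiv), anisole (5 equiv, as solvent), 0 °C → rt
Reagents that add atoms: none
Why: Friedel–Crafts hydroarylation, in which the AlCl3-activated β,β-dimethylacrylate reacts as a tertiary cation at the unhindered para position of anisole and so supplies the aryl–CMe2 bond that later flanks the spiro centre.

Step 2
Reactants: 3 methyl 3-(4-methoxyphenyl)-3-methylbutanoate
Product: 4 methyl 3-(4-hydroxyphenyl)-3-methylbutanoate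
Conditions: BBr3 (1.5 equiv), CH2Cl2, −78 → 0 °C; ice/NaHCO3
Reagents that add atoms: none
Why: Lewis-acid cleavage of the aryl methyl ether (BBr3 demethylation), faster than ester cleavage at low temperature and placed here because no later intermediate tolerates such a reagent.

Step 3
Reactants: 4 methyl 3-(4-hydroxyphenyl)-3-methylbutanoate
Product: 5 methyl 3-[4-(tert-butyldimethylsilyloxy)phenyl]-3-methylbutanoate
Conditions: TBSCl, imidazole, DMF, rt
Reagents that add atoms: tert-butyldimethylsilyl chloride, CC(C)(C)[Si](C)(C)Cl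
Why: Standard phenol silylation; the aryl silyl ether should survive hydride, enamine and Lewis-acid steps and can later be removed selectively beside an alkyl silyl ether.

Step 4
Reactants: 5 methyl 3-[4-(tert-butyldimethylsilyloxy)phenyl]-3-methylbutanoate
Product: 6 3-[4-(tert-butyldimethylsilyloxy)phenyl]-3-methylbutanal
Conditions: iBu2AlH (1.1 equiv), CH2Cl2, −78 °C; aq. potassium sodium tartrate
Reagents that add atoms: none
Why: Partial ester reduction, the tetrahedral aluminium hemiacetal of this β-quaternary ester being stable at −78 °C and collapsing to the aldehyde only on work-up.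

Step 5
Reactants: 6 3-[4-(tert-butyldimethylsilyloxy)phenyl]-3-methylbutanal
Product: 7 (2R)-2-bromo-3-[4-(tert-butyldimethylsilyloxy)phenyl]-3-methylbutanal
Conditions: (R)-2-{bis[3,5-bis(trifluoromethyl)phenyl][(trimethylsilyl)oxy]methyl}pyrrolidine (10 mol%), 4,4-dibromo-2,6-di-tert-butylcyclohexa-2,5-dienone (1.05 equiv), PhCO2H (10 mol%), trace H2O, CH2Cl2/pentane 1:1, −40 °C; cold silica filtration, used at once
Reagents that add atoms: 4,4-dibromo-2,6-di-tert-butylcyclohexa-2,5-dienone, O=C1C(C(C)(C)C)=CC(Br)(Br)C=C1C(C)(C)C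
Why: Enamine-catalysed asymmetric α-bromination, in which the E-enamine turned away from the diarylmethyl group is brominated on its unshielded face by the mild dienone reagent, which should set C2 as R without brominating the arene.

Step 6
Reactants: 7 (2R)-2-bromo-3-[4-(tert-butyldimethylsilyloxy)phenyl]-3-methylbutanal; 8 (2-bromoallyl)trimethylsilane
Product: 9 (4S,5R)-2,5-dibromo-6-[4-(tert-butyldimethylsilyloxy)phenyl]-6-methylhept-1-en-4-ol
Conditions: TiCl4 (1.1 equiv), CH2Cl2, −78 °C
Reagents that add atoms: none
Why: Hosomi–Sakurai allylation through an open transition state, where the Cornforth/polar Felkin–Anh preference (attack anti to the C–Br bond, past H and away from the CMe2Ar group) should give the 4,5-anti bromohydrin and so set the carbinol (future C3) as S.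

Step 7
Reactants: 9 (4S,5R)-2,5-dibromo-6-[4-(tert-butyldimethylsilyloxy)phenyl]-6-methylhept-1-en-4-ol
Product: 10 (4S,5R)-2,5-dibromo-4-(tert-butyldimethylsilyloxy)-6-[4-(tert-butyldimethylsilyloxy)phenyl]-6-methylhept-1-ene
Conditions: TBSOTf, 2,6-lutidine, CH2Cl2, −78 → 0 °C
Reagents that add atoms: tert-butyldimethylsilyl trifluoromethanesulfonate, CC(C)(C)[Si](C)(C)OS(=O)(=O)C(F)(F)F
Why: Silyl triflate silylation of the hindered secondary alcohol under a weak base, which blocks epoxide formation from the anti bromohydrin in the basic key step.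

Step 8
Reactants: 10 (4S,5R)-2,5-dibromo-4-(tert-butyldimethylsilyloxy)-6-[4-(tert-butyldimethylsilyloxy)phenyl]-6-methylhept-1-ene
Product: 11 4-[(3R,4S)-3,6-dibromo-4-(tert-butyldimethylsilyloxy)-2-methylhept-6-en-2-yl]phenol
Conditions: KHF2, MeOH, rt
Reagents that add atoms: none
Why: Chemoselective desilylation, the aryl silyl ether being far more labile to bifluoride than the secondary alkyl silyl ether, while both bromides are inert.

Step 9
Reactants: 11 4-[(3R,4S)-3,6-dibromo-4-(tert-butyldimethylsilyloxy)-2-methylhept-6-en-2-yl]phenol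
Product: 12 (2R,3S)-2-bromo-3-(tert-butyldimethylsilyloxy)-1,1-dimethyl-5-methylidenespiro[5.5]undeca-7,10-dien-9-one
Conditions: Pd2(dba)3 (2.5 mol%), XPhos (2-dicyclohexylphosphino-2',4',6'-triisopropylbiphenyl, 7.5 mol%), K2CO3 (2 equiv), toluene, 100 °C
Reagents that add atoms: none
Why: Proposed new method: zerovalent palladium inserts into the alkenyl C–Br bond, carbonate converts the phenol into a phenoxide that replaces bromide on palladium, the para carbon (future C6) then binds palladium with loss of aromaticity, and reductive elimination joins C6 to the alkenyl carbon C5. The closest known reaction is the palladium-catalysed intramolecular arylative dearomatisation of para-tethered phenols with aryl bromides to spirocyclohexadienones; an alkenyl bromide on a saturated tether is the untested element, although alkenyl halides are established partners in the related intramolecular enolate alkenylation. Ring A (C1–C6) closes in a 6-exo sense through a seven-membered palladacycle, the C5=CH2 bond staying outside the ring and the gem-dimethyl group favouring the folded tether. No stereocentre is formed, since C6 carries two identical enone arms, and C2 and C3 pass through unchanged. The step needs insertion at the sp2 C–Br bond and not at the neopentyl-type secondary C2–Br bond (secured by the much higher reactivity of alkenyl bromides and the hindrance at C2), C- and not O-coupling (the oxygen cannot reach C5 through the tether, and ortho attack would give a strained bridged ring), and a base too weak to eliminate HBr (K2CO3).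

Step 10
Reactants: 12 (2R,3S)-2-bromo-3-(tert-butyldimethylsilyloxy)-1,1-dimethyl-5-methylidenespiro[5.5]undeca-7,10-dien-9-one
Product: 13 (2R,3S)-2-bromo-3-hydroxy-1,1-dimethyl-5-methylidenespiro[5.5]undeca-7,10-dien-9-one
Conditions: HF·pyridine, pyridine, THF, 0 °C → rt
Reagents that add atoms: none
Why: Fluoride desilylation under non-basic conditions frees the C3 hydroxyl without starting an uncontrolled conjugate addition.

Step 11
Reactants: 13 (2R,3S)-2-bromo-3-hydroxy-1,1-dimethyl-5-methylidenespiro[5.5]undeca-7,10-dien-9-one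
Product: 15 (2R,3S,6R,7R)-2-bromo-3,7-epoxy-1,1-dimethyl-5-methylidenespiro[5.5]undec-10-en-9-one, via potassium dienolate 14 (not isolated)
Conditions: KN(SiMe3)2 (1.05 equiv), THF, −78 → 0 °C; then AcOH (2 equiv), −78 °C
Reagents that add atoms: none
Why: Intramolecular oxa-Michael addition, in which the C3 alkoxide can reach only the enone carbon C7 on its own face of ring A (ring A as a boat), giving a 2-oxabicyclo[2.2.2]octane whose formation is driven by the more stable dienolate and locked by cold C8 protonation; this distinguishes the two arms at C6 (now R), and the C7 centre is erased later.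

Step 12
Reactants: 15 (2R,3S,6R,7R)-2-bromo-3,7-epoxy-1,1-dimethyl-5-methylidenespiro[5.5]undec-10-en-9-one
Product: 17 (2R,3S,6R,7R)-2-bromo-3,7-epoxy-1,1-dimethyl-5-methylidenespiro[5.5]undecan-9-one, via silyl enol ether 16 (not isolated)
Conditions: [(Ph3P)CuH]6 (5 mol%), PhMe2SiH (1.5 equiv), toluene, rt; then 1 M aq. HCl, THF, 0 °C
Reagents that add atoms: none
Why: Copper-hydride-catalysed conjugate hydrosilylation reduces only the remaining enone (C10=C11), sparing the 1,1-disubstituted alkene, the secondary bromide and the β-alkoxy ketone, and brief acid hydrolysis of the enol ether gives the ketone without enolisation toward C8.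

Step 13
Reactants: 17 (2R,3S,6R,7R)-2-bromo-3,7-epoxy-1,1-dimethyl-5-methylidenespiro[5.5]undecan-9-one
Product: 19 (2R,3S,6R)-2-bromo-1,1-dimethyl-5-methylidene-3-(triethylsilyloxy)spiro[5.5]undec-7-en-9-one, via hydroxy enone 18 (not isolated)
Conditions: DBU (1.0 equiv), CH2Cl2, rt; then Et3SiCl, imidazole, 0 °C → rt
Reagents that add atoms: chlorotriethylsilane, CC[Si](Cl)(CC)CC
Why: Base-mediated retro-oxa-Michael (E1cB) releases the strain of the bicyclic ether and unveils the C7=C8 enone on the arm cis to the C3 oxygen, and silylation of the freed hydroxyl makes the opening irreversible and protects C3 for the end game.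

Step 14
Reactants: 19 (2R,3S,6R)-2-bromo-1,1-dimethyl-5-methylidene-3-(triethylsilyloxy)spiro[5.5]undec-7-en-9-one
Product: 22 (2R,3S,6R,8R)-2,8-dibromo-1,1-dimethyl-5-methylidene-3-(triethylsilyloxy)spiro[5.5]undecan-9-one, via silyl enol ether 20 (not isolated), via axial 8-epimer 21 (not isolated)
Conditions: [(Ph3P)CuH]6 (5 mol%), PhMe2SiH (1.2 equiv), toluene, rt; then NBS (1.3 equiv), THF, −78 °C; then LiBr (2 equiv), acetone, rt
Reagents that add atoms: N-bromosuccinimide, O=C1CCC(=O)N1Br
Why: Conjugate hydrosilylation gives the C8=C9 silyl enol ether regiospecifically, NBS brominates C8, and bromide exchange (SN2 at the α-keto carbon) equilibrates the epimers to the equatorial bromide, which avoids the 1,3-diaxial contact with C5 and lies cis to C1, so C8 should be set as R under thermodynamic control.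

Step 15
Reactants: 22 (2R,3S,6R,8R)-2,8-dibromo-1,1-dimethyl-5-methylidene-3-(triethylsilyloxy)spiro[5.5]undecan-9-one
Product: 23 (2R,3S,6R,8R,9R)-2,8-dibromo-1,1,9-trimethyl-5-methylidene-3-(triethylsilyloxy)spiro[5.5]undecan-9-ol
Conditions: AlMe3 (3 equiv), toluene, −40 → 0 °C
Reagents that add atoms: trimethylaluminium, C[Al](C)C
Why: Carbonyl methylation with excess AlMe3 in a hydrocarbon solvent, a non-basic reagent that avoids enolisation and debromination and is expected to deliver methyl axially (six-centre transition state with two aluminium centres, equatorial attack being disfavoured by the eclipsed equatorial C8–Br), giving the equatorial C9 hydroxyl trans to bromine (C9 R).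

Step 16
Reactants: 23 (2R,3S,6R,8R,9R)-2,8-dibromo-1,1,9-trimethyl-5-methylidene-3-(triethylsilyloxy)spiro[5.5]undecan-9-ol
Product: 25 (2R,3S,6R,8R,9R)-2,8-dibromo-9-chloro-1,1,9-trimethyl-5-methylidenespiro[5.5]undecan-3-ol, via triethylsilyl ether 24 (not isolated)
Conditions: SOCl2 (1.3 equiv), 2,6-di-tert-butyl-4-methylpyridine (2 equiv), CH2Cl2, −40 → 0 °C; then MeOH, PPTS (cat.), rt
Reagents that add atoms: thionyl chloride, O=S(Cl)Cl
Why: Internal substitution (SNi) of the tertiary chlorosulfite, supported by neighbouring-group participation of the C8 bromine (bromonium relay), returns chloride to the face the oxygen left and anti to bromine, so C9–Cl should form with retention and trans to C8–Br, and buffered methanolysis then frees the C3 hydroxyl.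

**Compound list**
1 | anisole | COc1ccccc1 | starting material
2 | methyl 3-methylbut-2-enoate | COC(=O)C=C(C)C | starting material
3 | methyl 3-(4-methoxyphenyl)-3-methylbutanoate | COC(=O)CC(C)(C)c1ccc(OC)cc1 | intermediate
4 | methyl 3-(4-hydroxyphenyl)-3-methylbutanoate | COC(=O)CC(C)(C)c1ccc(O)cc1 | intermediate
5 | methyl 3-[4-(tert-butyldimethylsilyloxy)phenyl]-3-methylbutanoate | COC(=O)CC(C)(C)c1ccc(O[Si](C)(C)C(C)(C)C)cc1 | intermediate
6 | 3-[4-(tert-butyldimethylsilyloxy)phenyl]-3-methylbutanal | O=CCC(C)(C)c1ccc(O[Si](C)(C)C(C)(C)C)cc1 | intermediate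
7 | (2R)-2-bromo-3-[4-(tert-butyldimethylsilyloxy)phenyl]-3-methylbutanal | O=C[C@H](Br)C(C)(C)c1ccc(O[Si](C)(C)C(C)(C)C)cc1 | intermediate
8 | (2-bromoallyl)trimethylsilane | C=C(Br)C[Si](C)(C)C | starting material
9 | (4S,5R)-2,5-dibromo-6-[4-(tert-butyldimethylsilyloxy)phenyl]-6-methylhept-1-en-4-ol | C=C(Br)C[C@H](O)[C@H](Br)C(C)(C)c1ccc(O[Si](C)(C)C(C)(C)C)cc1 | intermediate
10 | (4S,5R)-2,5-dibromo-4-(tert-butyldimethylsilyloxy)-6-[4-(tert-butyldimethylsilyloxy)phenyl]-6-methylhept-1-ene | C=C(Br)C[C@H](O[Si](C)(C)C(C)(C)C)[C@H](Br)C(C)(C)c1ccc(O[Si](C)(C)C(C)(C)C)cc1 | intermediate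
11 | 4-[(3R,4S)-3,6-dibromo-4-(tert-butyldimethylsilyloxy)-2-methylhept-6-en-2-yl]phenol (key-step precursor) | C=C(Br)C[C@H](O[Si](C)(C)C(C)(C)C)[C@H](Br)C(C)(C)c1ccc(O)cc1 | intermediate
12 | (2R,3S)-2-bromo-3-(tert-butyldimethylsilyloxy)-1,1-dimethyl-5-methylidenespiro[5.5]undeca-7,10-dien-9-one (key-step product) | C=C1C[C@H](O[Si](C)(C)C(C)(C)C)[C@H](Br)C(C)(C)C12C=CC(=O)C=C2 | intermediate
13 | (2R,3S)-2-bromo-3-hydroxy-1,1-dimethyl-5-methylidenespiro[5.5]undeca-7,10-dien-9-one | C=C1C[C@H](O)[C@H](Br)C(C)(C)C12C=CC(=O)C=C2 | intermediate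
14 | potassium dienolate of 15 (C3–O–C7 ether bridge, C8=C9 enolate, C10=C11 alkene; not isolated) | C=C1C[C@@H]2O[C@@H]3C=C([O-])C=C[C@]13C(C)(C)[C@H]2Br.[K+] | intermediate
15 | (2R,3S,6R,7R)-2-bromo-3,7-epoxy-1,1-dimethyl-5-methylidenespiro[5.5]undec-10-en-9-one (ether oxygen links C3 and C7) | C=C1C[C@@H]2O[C@@H]3CC(=O)C=C[C@]13C(C)(C)[C@H]2Br | intermediate
16 | dimethyl(phenyl)silyl enol ether (C9=C10) of 17 (not isolated) | C=C1C[C@@H]2O[C@@H]3CC(O[Si](C)(C)c4ccccc4)=CC[C@]13C(C)(C)[C@H]2Br | intermediate
17 | (2R,3S,6R,7R)-2-bromo-3,7-epoxy-1,1-dimethyl-5-methylidenespiro[5.5]undecan-9-one | C=C1C[C@@H]2O[C@@H]3CC(=O)CC[C@]13C(C)(C)[C@H]2Br | intermediate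
18 | (2R,3S,6R)-2-bromo-3-hydroxy-1,1-dimethyl-5-methylidenespiro[5.5]undec-7-en-9-one (enone arm cis to the C3 hydroxyl; not isolated) | C=C1C[C@H](O)[C@H](Br)C(C)(C)[C@@]12CCC(=O)C=C2 | intermediate
19 | (2R,3S,6R)-2-bromo-1,1-dimethyl-5-methylidene-3-(triethylsilyloxy)spiro[5.5]undec-7-en-9-one | C=C1C[C@H](O[Si](CC)(CC)CC)[C@H](Br)C(C)(C)[C@@]12CCC(=O)C=C2 | intermediate
20 | (2R,3S,6R)-2-bromo-9-[dimethyl(phenyl)silyloxy]-1,1-dimethyl-5-methylidene-3-(triethylsilyloxy)spiro[5.5]undec-8-ene (not isolated) | C=C1C[C@H](O[Si](CC)(CC)CC)[C@H](Br)C(C)(C)[C@@]12CCC(O[Si](C)(C)c3ccccc3)=CC2 | intermediate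
21 | (2R,3S,6R,8S)-2,8-dibromo-1,1-dimethyl-5-methylidene-3-(triethylsilyloxy)spiro[5.5]undecan-9-one (axial C8–Br; not isolated) | C=C1C[C@H](O[Si](CC)(CC)CC)[C@H](Br)C(C)(C)[C@@]12CCC(=O)[C@@H](Br)C2 | intermediate
22 | (2R,3S,6R,8R)-2,8-dibromo-1,1-dimethyl-5-methylidene-3-(triethylsilyloxy)spiro[5.5]undecan-9-one (equatorial C8–Br) | C=C1C[C@H](O[Si](CC)(CC)CC)[C@H](Br)C(C)(C)[C@@]12CCC(=O)[C@H](Br)C2 | intermediate
23 | (2R,3S,6R,8R,9R)-2,8-dibromo-1,1,9-trimethyl-5-methylidene-3-(triethylsilyloxy)spiro[5.5]undecan-9-ol | C=C1C[C@H](O[Si](CC)(CC)CC)[C@H](Br)C(C)(C)[C@@]12CC[C@@](C)(O)[C@H](Br)C2 | intermediate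
24 | triethylsilyl ether of the target (not isolated) | C=C1C[C@H](O[Si](CC)(CC)CC)[C@H](Br)C(C)(C)[C@@]12CC[C@@](C)(Cl)[C@H](Br)C2 | intermediate
25 | (2R,3S,6R,8R,9R)-2,8-dibromo-9-chloro-1,1,9-trimethyl-5-methylidenespiro[5.5]undecan-3-ol | C=C1C[C@H](O)[C@H](Br)C(C)(C)[C@@]12CC[C@@](C)(Cl)[C@H](Br)C2 | target

**Step count and risks**
Total steps: 16. Longest linear sequence: 16 steps (anisole to 25).

Steps most likely to fail:

1. Step 9 (proposed new method). After insertion into the alkenyl C–Br bond, C–C reductive elimination at the doubly neopentyl para carbon may be too slow, so the alkenylpalladium species decays by protodebromination or β-hydride loss to an allene and ring A does not close. The fallback uses the known gold-catalysed dearomative ipso-carbocyclisation of para-hydroxyaryl alkynes. It sets out from 7: BF3·OEt2-mediated addition of tributyl(propa-1,2-dienyl)stannane should give, under the same Cornforth control, the homopropargylic bromohydrin (4S,5R)-5-bromo-6-[4-(tert-butyldimethylsilyloxy)phenyl]-6-methylhept-1-yn-4-ol F1. Silylation (TBSOTf, 2,6-lutidine) gives the bis-silyl ether F2, and KHF2 in MeOH frees the phenol F3. The cationic gold complex (tBu2(2-biphenylyl)P)Au(NCMe)SbF6 in CH2Cl2 then activates the terminal alkyne for 6-exo-dig attack by the para carbon; protodeauration leaves the exocyclic methylene. The route is rejoined at 12.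

2. Step 11. Ring A has to flip into a boat, and the strained bicyclic dienolate may not be favoured over the open alkoxide, so that protonation simply returns 13; the cis-bromohydrin alkoxide may meanwhile lose bromide by hydride shift. The fallback replaces substrate control by catalyst control and sets out from 12: a desymmetrising conjugate reduction with CuH generated from Cu(OAc)2, one enantiomer of DTBM-SEGPHOS and a silane reduces one enone arm only. The ligand antipode is chosen so that hydride goes to the arm trans to the C3 oxygen, giving the silyl-protected enone (2R,3S,6R)-2-bromo-3-(tert-butyldimethylsilyloxy)-1,1-dimethyl-5-methylidenespiro[5.5]undec-7-en-9-one F4. HF·pyridine then gives 18, where the route is rejoined (silylation to 19 as in step 13).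

3. Step 5. The amine catalyst or handling may enolise the α-bromo aldehyde and erode the C2 configuration before the allylation fixes it, and facial control of the bromination may be incomplete for this β-quaternary aldehyde. The fallback sets C2 with a covalently bound auxiliary and sets out from 6: oxidation (NaClO2, NaH2PO4, 2-methylbut-2-ene) gives the acid F5. Coupling of its pivaloyl mixed anhydride with lithiated (R)-4-benzyl-1,3-oxazolidin-2-one gives the imide F6. Boron enolate formation (Bu2BOTf, iPr2NEt) and bromination with NBS on the face away from the benzyl group give the (2R)-bromo imide F7, whose diastereomers can be separated. LiBH4 reduction gives the bromo alcohol F8, and Dess–Martin oxidation returns to 7.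

**Further compounds**
F1 | step 9 | (4S,5R)-5-bromo-6-[4-(tert-butyldimethylsilyloxy)phenyl]-6-methylhept-1-yn-4-ol | C#CC[C@H](O)[C@H](Br)C(C)(C)c1ccc(O[Si](C)(C)C(C)(C)C)cc1
F2 | step 9 | (4S,5R)-5-bromo-4-(tert-butyldimethylsilyloxy)-6-[4-(tert-butyldimethylsilyloxy)phenyl]-6-methylhept-1-yne | C#CC[C@H](O[Si](C)(C)C(C)(C)C)[C@H](Br)C(C)(C)c1ccc(O[Si](C)(C)C(C)(C)C)cc1
F3 | step 9 | 4-[(3R,4S)-3-bromo-4-(tert-butyldimethylsilyloxy)-2-methylhept-6-yn-2-yl]phenol | C#CC[C@H](O[Si](C)(C)C(C)(C)C)[C@H](Br)C(C)(C)c1ccc(O)cc1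
F4 | step 11 | (2R,3S,6R)-2-bromo-3-(tert-butyldimethylsilyloxy)-1,1-dimethyl-5-methylidenespiro[5.5]undec-7-en-9-one | C=C1C[C@H](O[Si](C)(C)C(C)(C)C)[C@H](Br)C(C)(C)[C@@]12CCC(=O)C=C2
F5 | step 5 | 3-[4-(tert-butyldimethylsilyloxy)phenyl]-3-methylbutanoic acid | OC(=O)CC(C)(C)c1ccc(O[Si](C)(C)C(C)(C)C)cc1
F6 | step 5 | (4R)-4-benzyl-3-{3-[4-(tert-butyldimethylsilyloxy)phenyl]-3-methylbutanoyl}-1,3-oxazolidin-2-one | O=C(CC(C)(C)c1ccc(O[Si](C)(C)C(C)(C)C)cc1)N1[C@H](Cc2ccccc2)COC1=O
F7 | step 5 | (4R)-4-benzyl-3-{(2R)-2-bromo-3-[4-(tert-butyldimethylsilyloxy)phenyl]-3-methylbutanoyl}-1,3-oxazolidin-2-one | O=C([C@H](Br)C(C)(C)c1ccc(O[Si](C)(C)C(C)(C)C)cc1)N1[C@H](Cc2ccccc2)COC1=O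
F8 | step 5 | (2R)-2-bromo-3-[4-(tert-butyldimethylsilyloxy)phenyl]-3-methylbutan-1-ol | OC[C@H](Br)C(C)(C)c1ccc(O[Si](C)(C)C(C)(C)C)cc1
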